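**Strategy.** Each 2H-isoquinoline-6,8-dione half is a push–pull system: N2 feeds C6=O through C3=C4–C4a=C5 and C8=O through C1=C8a. Hence C1 is a formyl carbon on C8a, C4a a vinylogous-ester carbon, and N2–C3=C4 the enamine of a methyl ketone. The C2 axis through the butane tether allows two-directional work. The key step is a double formal [3+3] aza-annulation: the bis-ketimine of butane-1,4-diamine with the dienyl methyl ketone condenses with two equivalents of an enantioenriched, chlorinated 2-formyl-3-methoxy o-quinol acetate. It forms C4–C4a (addition–elimination) and N2–C1 (condensation) in both pyridone rings and gives the target directly.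

Key step: step 8

Remarks on the chemistry:
- Quinols 12–15 are vinylogous acids; each is drawn as one tautomer, and CIP descriptors refer to that tautomer. Their ring atoms are called by the isoquinoline numbering of the target (dienone C1/C2/C3/C4/C5/C6 = target C6/C5/C4a/C8a/C8/C7).
- The C=N geometry of 8 is left undefined; the isomers interconvert and converge.
- 2,4-Dihydroxy-6-methoxybenzaldehyde (9) is taken as commercially available.

**Step 1**
Reactants: 1 (S)-2-methylbutan-1-ol; 2 2-(triphenylphosphoranylidene)propanal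
Product: 4 (2E,4S)-2,4-dimethylhex-2-enal, via (S)-2-methylbutanal 3 (not isolated)
Conditions: TEMPO (cat.), PhI(OAc)2, CH2Cl2, rt; then 2, 40 °C
Reagents that add atoms: none
Why: TEMPO/PhI(OAc)2 oxidation stops at the α-branched aldehyde, and trapping it in the same flask with the stabilised formyl ylide (Wittig reaction) should give the E-trisubstituted enal before the labile chiral-pool stereocentre can epimerise.

**Step 2**
Reactants: 4 (2E,4S)-2,4-dimethylhex-2-enal; 5 1-(triphenylphosphoranylidene)propan-2-one
Product: 6 (3E,5E,7S)-5,7-dimethylnona-3,5-dien-2-one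
Conditions: PhMe, 90 °C
Reagents that add atoms: none
Why: Wittig reaction of a stabilised acetonyl ylide with an enal is E-selective and does not touch the allylic stereocentre.

**Step 3**
Reactants: 6 (3E,5E,7S)-5,7-dimethylnona-3,5-dien-2-one (2 equiv); 7 butane-1,4-diamine
Product: 8 N,N'-(butane-1,4-diyl)bis[(3E,5E,7S)-5,7-dimethylnona-3,5-dien-2-imine]
Conditions: 4 Å MS, CH2Cl2, rt; filtered, concentrated, used crude
Reagents that add atoms: none
Why: Dehydrative imine formation between a primary amine and a methyl ketone is driven by water removal, whereas competing conjugate addition of the amine is reversible.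

**Step 4**
Reactants: 9 2,4-dihydroxy-6-methoxybenzaldehyde
Product: 10 2,4-dihydroxy-6-methoxy-3-methylbenzaldehyde
Conditions: MeI, KOH, MeOH, 0 °C → rt
Reagents that add atoms: iodomethane CI
Why: C-alkylation of the resorcinol dianion should occur at C3, the carbon ortho to both phenoxide oxygens, as for related 2,4-dihydroxybenzaldehydes.

**Step 5**
Reactants: 10 2,4-dihydroxy-6-methoxy-3-methylbenzaldehyde
Product: 11 3-chloro-4,6-dihydroxy-2-methoxy-5-methylbenzaldehyde
Conditions: NCS, MeCN, 0 °C → rt
Reagents that add atoms: N-chlorosuccinimide O=C1CCC(=O)N1Cl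
Why: Electrophilic aromatic chlorination can only occur at the single unsubstituted ring position, which is activated by three oxygen substituents.

**Step 6**
Reactants: 11 3-chloro-4,6-dihydroxy-2-methoxy-5-methylbenzaldehyde
Product: 12 (6S)-2-chloro-4-formyl-5,6-dihydroxy-3-methoxy-6-methylcyclohexa-2,4-dien-1-one
Conditions: [Cu(CH3CN)4]PF6, (−)-sparteine, O2, iPr2NEt, DMAP, CH2Cl2, −78 → −10 °C; 1 M HCl work-up
Reagents that add atoms: dioxygen O=O
Why: Enantioselective oxidative dearomatisation by the copper–dioxygen–sparteine complex should hydroxylate the phenoxide at the methyl-bearing carbon between the two oxygens; the diamine controls the face, and (−)-sparteine is chosen because on 6-substituted 2,4-dihydroxy-3-methylbenzaldehydes it is expected to give the spatial arrangement needed here (the (+)-sparteine surrogate would be used if the sense proved inverted).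

**Step 7**
Reactants: 12 (6S)-2-chloro-4-formyl-5,6-dihydroxy-3-methoxy-6-methylcyclohexa-2,4-dien-1-one
Product: 14 (6S)-6-acetoxy-2-chloro-4-formyl-5-hydroxy-3-methoxy-6-methylcyclohexa-2,4-dien-1-one, via enol acetate diacetate 13 (not isolated)
Conditions: Ac2O, DMAP, pyridine, CH2Cl2, 0 °C → rt; then MeOH, NaHCO3, 0 °C
Reagents that add atoms: acetic anhydride CC(=O)OC(C)=O
Why: DMAP-catalysed acylation esterifies both the tertiary alcohol and the acidic enol, and the enol acetate (a vinylogous anhydride) should be cleaved selectively by mild methanolysis, leaving the tertiary acetate.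

**Step 8**
Reactants: 8 N,N'-(butane-1,4-diyl)bis[(3E,5E,7S)-5,7-dimethylnona-3,5-dien-2-imine]; 14 (6S)-6-acetoxy-2-chloro-4-formyl-5-hydroxy-3-methoxy-6-methylcyclohexa-2,4-dien-1-one (2.1 equiv)
Product: 16 penazaphilone I, via open-chain bis(vinylogous amide) 15 (not isolated)
Conditions: 4 Å MS, CH2Cl2, 0 → 40 °C
Reagents that add atoms: none
Why: Proposed new method: each ketimine reacts through its secondary-enamine tautomer (exchange mediated by the acidic enol of 14): C4 adds to C4a, the β-carbon of the alkylidene keto-aldehyde tautomer of 14, methoxide leaves (addition–elimination) to give vinylogous amide 15, and N2–H then condenses with the formyl carbon C1, loss of water and of the enol proton giving the neutral pyridone. The closest known reaction types are the aza-annulation of N-alkyl ketimines with alkoxymethylene 1,3-dicarbonyl compounds to N-alkylpyridones and the enamine/3-formylchromone pyridine synthesis; new here is the dearomatised o-quinol acetate as the three-carbon 1,3-dielectrophile. Each pyridone ring closes by 6-exo-trig attack of N2 on the formyl C=O, after the intermolecular C4–C4a bond has been made. No stereocentre is formed; C7 is quaternary, non-enolisable and protected from α-ketol shift by its acetate, and the side-chain centre is remote from the reacting sites. The step needs the C4-to-C4a and N2-to-C1 pairing: methoxy on C4a is the only vinylic leaving group offered to the soft carbon terminus, the formyl group is the only unhindered carbonyl for nitrogen (C8=O is flanked by quaternary C7), and the carbocycle holds C4 and C1 cis across C4a=C8a. Sieves exclude water so that no free amine forms to cap the formyl group or cleave the acetates.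

**Compound list**
1 | (S)-2-methylbutan-1-ol | CC[C@H](C)CO | starting material
2 | 2-(triphenylphosphoranylidene)propanal | CC(C=O)=P(c1ccccc1)(c1ccccc1)c1ccccc1 | starting material
3 | (S)-2-methylbutanal | CC[C@H](C)C=O | intermediate (not isolated)
4 | (2E,4S)-2,4-dimethylhex-2-enal | CC[C@H](C)/C=C(C)/C=O | intermediate
5 | 1-(triphenylphosphoranylidene)propan-2-one | CC(=O)C=P(c1ccccc1)(c1ccccc1)c1ccccc1 | starting material
6 | (3E,5E,7S)-5,7-dimethylnona-3,5-dien-2-one | CC[C@H](C)/C=C(C)/C=C/C(C)=O | intermediate
7 | butane-1,4-diamine | NCCCCN | starting material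
8 | N,N'-(butane-1,4-diyl)bis[(3E,5E,7S)-5,7-dimethylnona-3,5-dien-2-imine] | CC[C@H](C)/C=C(C)/C=C/C(C)=NCCCCN=C(C)/C=C/C(C)=C/[C@@H](C)CC | intermediate
9 | 2,4-dihydroxy-6-methoxybenzaldehyde | COc1cc(O)cc(O)c1C=O | starting material
10 | 2,4-dihydroxy-6-methoxy-3-methylbenzaldehyde | COc1cc(O)c(C)c(O)c1C=O | intermediate
11 | 3-chloro-4,6-dihydroxy-2-methoxy-5-methylbenzaldehyde | COc1c(Cl)c(O)c(C)c(O)c1C=O | intermediate
12 | (6S)-2-chloro-4-formyl-5,6-dihydroxy-3-methoxy-6-methylcyclohexa-2,4-dien-1-one | O=CC1=C(O)[C@](C)(O)C(=O)C(Cl)=C1OC | intermediate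
13 | (6S)-5,6-diacetoxy-2-chloro-4-formyl-3-methoxy-6-methylcyclohexa-2,4-dien-1-one (enol acetate and tertiary acetate) | O=CC1=C(OC(C)=O)[C@](C)(OC(C)=O)C(=O)C(Cl)=C1OC | intermediate (not isolated)
14 | (6S)-6-acetoxy-2-chloro-4-formyl-5-hydroxy-3-methoxy-6-methylcyclohexa-2,4-dien-1-one | O=CC1=C(O)[C@](C)(OC(C)=O)C(=O)C(Cl)=C1OC | intermediate
15 | open-chain bis(vinylogous amide): each imine methyl carbon bonded to C4a of a quinol acetate unit in place of methoxy, formyl groups still free, C7 configuration as in 14 | CC[C@H](C)/C=C(C)/C=C/C(NCCCCNC(/C=C/C(C)=C/[C@@H](C)CC)=CC1=C(C=O)C(=O)[C@](C)(OC(C)=O)C(O)=C1Cl)=CC1=C(C=O)C(=O)[C@](C)(OC(C)=O)C(O)=C1Cl | intermediate (not isolated)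
16 | penazaphilone I: 2,2'-(butane-1,4-diyl)bis[(7S)-7-acetoxy-5-chloro-3-[(1E,3E,5S)-3,5-dimethylhepta-1,3-dien-1-yl]-7-methylisoquinoline-6,8(2H,7H)-dione] | CC[C@H](C)/C=C(C)/C=C/C1=CC2=C(Cl)C(=O)[C@@](C)(OC(C)=O)C(=O)C2=CN1CCCCN1C=C2C(=O)[C@](C)(OC(C)=O)C(=O)C(Cl)=C2C=C1/C=C/C(C)=C/[C@@H](C)CC | target

**Step count and risks**
Total steps: 8. Longest linear sequence: 5 steps (steps 4, 5, 6, 7, 8); the side-chain branch (steps 1, 2, 3) joins at step 8.

Steps most likely to fail:

1. Step 8 (proposed new method). The two termini may pair the wrong way round (carbon attacking the formyl group, nitrogen displacing methoxide). The reaction may also stall, because proton transfer from the acidic quinol to the ketimine turns the electrophile into its unreactive enolate and the nucleophile into an iminium ion that hydrolyses. The fallback sets out from 6 and comes back at 16; it builds the oxygen heterocycle by the established alkynylbenzaldehyde chemistry of azaphilones and exchanges ring oxygen for nitrogen at the end. Ketone 6 is converted with LiN(iPr)2 and ClP(O)(OEt)2 into diethyl (3E,5E,7S)-5,7-dimethylnona-1,3,5-trien-2-yl phosphate F1, which a second treatment with LiN(iPr)2 turns into (3E,5E,7S)-5,7-dimethylnona-3,5-dien-1-yne F2. Commercial 1-bromo-3,5-dimethoxybenzene is formylated (POCl3, DMF) to 2-bromo-4,6-dimethoxybenzaldehyde F3, demethylated (BBr3) to 2-bromo-4,6-dihydroxybenzaldehyde F4 and C-methylated (MeI, KOH) to 6-bromo-2,4-dihydroxy-3-methylbenzaldehyde F5. Sonogashira coupling of F2 with F5 (PdCl2(PPh3)2, CuI, Et3N) should give the alkynylbenzaldehyde F6. Oxidative dearomatisation under the conditions of step 6 should give the alkynyl quinol F7, which is cycloisomerised without isolation (KH2PO4/K2HPO4 buffer, MeCN) to the 7-hydroxyazaphilone F8. Acetylation (Ac2O, DMAP) gives the azaphilone acetate F9, and chlorination at C5 (NCS) the chloroazaphilone F10. Two equivalents of F10 and diamine 7 (Et3N, CH2Cl2, rt) should then give 16 by the ring-opening/ring-closing amine exchange typical of azaphilones.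

2. Step 6. Facial selectivity may be poor or inverted, or oxidation may take another course, because the fully substituted, chlorine-bearing phenol lies outside the substrates on which the copper–sparteine oxidation is established. The fallback sets out from 11 and comes back at 14, bypassing steps 6 and 7. Wessely acetoxylation with Pb(OAc)4 (AcOH/CH2Cl2, 0 °C) should give the racemic quinol acetate F11 in one step, and its enantiomers are separated by preparative chromatography on a chiral stationary phase to give 14.

3. Step 7. Acylation of the hindered tertiary alcohol may be incomplete, or the tertiary acetate may be lost (or the ring opened) while the enol acetate is cleaved. The fallback sets out from 12 and comes back at 16. The free quinol 12 is used with 8 under the conditions of step 8 to give the bis(tertiary alcohol) F12, and both hydroxy groups are acetylated last (Ac2O, DMAP, pyridine, CH2Cl2) to give 16.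

**Further compounds**
F1 | step 8 | diethyl (3E,5E,7S)-5,7-dimethylnona-1,3,5-trien-2-yl phosphate | CC[C@H](C)/C=C(C)/C=C/C(=C)OP(=O)(OCC)OCC
F2 | step 8 | (3E,5E,7S)-5,7-dimethylnona-3,5-dien-1-yne | CC[C@H](C)/C=C(C)/C=C/C#C
F3 | step 8 | 2-bromo-4,6-dimethoxybenzaldehyde | O=Cc1c(Br)cc(OC)cc1OC
F4 | step 8 | 2-bromo-4,6-dihydroxybenzaldehyde | O=Cc1c(Br)cc(O)cc1O
F5 | step 8 | 6-bromo-2,4-dihydroxy-3-methylbenzaldehyde | O=Cc1c(Br)cc(O)c(C)c1O
F6 | step 8 | 6-[(3E,5E,7S)-5,7-dimethylnona-3,5-dien-1-yn-1-yl]-2,4-dihydroxy-3-methylbenzaldehyde | CC[C@H](C)/C=C(C)/C=C/C#Cc1cc(O)c(C)c(O)c1C=O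
F7 | step 8 | alkynyl quinol (vinylogous acid) from dearomatisation of F6 | CC[C@H](C)/C=C(C)/C=C/C#CC1=CC(=O)[C@@](C)(O)C(O)=C1C=O
F8 | step 8 | (7R)-3-[(1E,3E,5S)-3,5-dimethylhepta-1,3-dien-1-yl]-7-hydroxy-7-methyl-6H-isochromene-6,8(7H)-dione | CC[C@H](C)/C=C(C)/C=C/C1=CC2=CC(=O)[C@@](C)(O)C(=O)C2=CO1
F9 | step 8 | (7R)-7-acetoxy-3-[(1E,3E,5S)-3,5-dimethylhepta-1,3-dien-1-yl]-7-methyl-6H-isochromene-6,8(7H)-dione | CC[C@H](C)/C=C(C)/C=C/C1=CC2=CC(=O)[C@@](C)(OC(C)=O)C(=O)C2=CO1
F10 | step 8 | (7S)-7-acetoxy-5-chloro-3-[(1E,3E,5S)-3,5-dimethylhepta-1,3-dien-1-yl]-7-methyl-6H-isochromene-6,8(7H)-dione | CC[C@H](C)/C=C(C)/C=C/C1=CC2=C(Cl)C(=O)[C@@](C)(OC(C)=O)C(=O)C2=CO1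
F11 | step 6 | racemic 6-acetoxy-2-chloro-4-formyl-5-hydroxy-3-methoxy-6-methylcyclohexa-2,4-dien-1-one | O=CC1=C(O)C(C)(OC(C)=O)C(=O)C(Cl)=C1OC
F12 | step 7 | 2,2'-(butane-1,4-diyl)bis[(7S)-5-chloro-3-[(1E,3E,5S)-3,5-dimethylhepta-1,3-dien-1-yl]-7-hydroxy-7-methylisoquinoline-6,8(2H,7H)-dione] | CC[C@H](C)/C=C(C)/C=C/C1=CC2=C(Cl)C(=O)[C@@](C)(O)C(=O)C2=CN1CCCCN1C=C2C(=O)[C@](C)(O)C(=O)C(Cl)=C2C=C1/C=C/C(C)=C/[C@@H](C)CC
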